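**Plan**
Numbering: C1 = ArCH(OH), C2 = the neighbouring stereocentre, C3–C5 = CH2–CH=CH(anisyl). The retrosynthesis cuts, in order, the ester O–CH2 bond, the C4=C5 double bond, the benzylic C1–O bond and the C1–C2 bond.
Enabling feature: C1 is benzylic on the 3,4-dimethoxyphenyl ring and 1,4-related to alkene carbon C4. With C4 at the acid oxidation level, the C1 oxygen and C1–C4 make up a five-membered lactone ring, so the C1–O bond can be made by oxidising a benzylic C–H bond of a 4-arylbutanoic acid.
Forward: Stobbe condensation and asymmetric hydrogenation give a benzylbutyrolactone, which is opened to a silyloxy acid. Anodic lactonisation then closes the only ring of the route, and reduction to the lactol with E-olefination opens it again. Desilylation, primary-selective Mitsunobu esterification and a last desilylation follow.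
Stereochemistry: C2 comes from Rh-catalysed asymmetric hydrogenation and C1 from substrate control in the lactonisation (aryl trans to the silyloxymethyl group). The E alkene comes from the phosphonate olefination, and the Z enoate from Ru-catalysed trans-hydrostannation of but-2-yn-1-ol, carried on with retention.

Key step: step 5

Assumption: [Rh(cod)((S,S)-Et-DuPHOS)]BF4 is taken to deliver the 3R half-ester 5, by analogy with other Stobbe-derived itaconate half-esters; the sense would be checked at lactone 7 and the (R,R) ligand used if it proves opposite.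

Step 1
Reactants: 1 3,4-dimethoxybenzaldehyde; 2 dimethyl succinate
Product: 4 (3E)-4-(3,4-dimethoxyphenyl)-3-(methoxycarbonyl)but-3-enoic acid, via paraconate lactone 3 (not isolated)
Conditions: NaOMe (2 equiv), MeOH, reflux; then aq. HCl
Reagents that add atoms: none
Why: Stobbe condensation: the succinate enolate adds to the non-enolisable aldehyde, the aldolate closes to paraconate 3, and irreversible base-induced ring opening should deliver the conjugated half-ester as its carboxylate with the aryl group trans to the ester (E).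

Step 2
Reactants: 4 (3E)-4-(3,4-dimethoxyphenyl)-3-(methoxycarbonyl)but-3-enoic acid
Product: 5 (3R)-4-(3,4-dimethoxyphenyl)-3-(methoxycarbonyl)butanoic acid
Conditions: H2 (5 bar), [Rh(cod)((S,S)-Et-DuPHOS)]BF4 (0.5 mol%), NaOMe (0.1 equiv), MeOH, rt
Reagents that add atoms: none
Why: Rhodium-catalysed asymmetric hydrogenation of an itaconate-type half-ester: carboxylate and alkene bind the metal as a chelate, so hydrogen should be delivered to one face of the trisubstituted alkene and set C2 of the target (the 3R centre of 5).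

Step 3
Reactants: 5 (3R)-4-(3,4-dimethoxyphenyl)-3-(methoxycarbonyl)butanoic acid
Product: 7 (4R)-4-[(3,4-dimethoxyphenyl)methyl]oxolan-2-one, via hydroxy acid 6 (not isolated)
Conditions: KOH (1 equiv), EtOH, 0 °C; CaCl2, NaBH4 (Ca(BH4)2 formed in the flask), −10 °C to rt; then 2 M HCl, rt
Reagents that add atoms: none
Why: Chemoselective borohydride reduction: Ca(BH4)2 should reduce the methyl ester while the carboxylate is inert, and acidification closes hydroxy acid 6 to the γ-lactone (acid-catalysed lactonisation) without touching the stereocentre.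

Step 4
Reactants: 7 (4R)-4-[(3,4-dimethoxyphenyl)methyl]oxolan-2-one
Product: 10 (3R)-4-[(tert-butyldiphenylsilyl)oxy]-3-[(3,4-dimethoxyphenyl)methyl]butanoic acid, via sodium hydroxy carboxylate 8 (not isolated), via bis-silylated silyl ester 9 (not isolated)
Conditions: NaOH (1.05 equiv), MeOH/H2O, rt, then evaporation to dryness; TBDPSCl (2.5 equiv), imidazole, DMF, rt; K2CO3, MeOH/THF/H2O, rt; then 1 M HCl to pH 4, 0 °C
Reagents that add atoms: sodium hydroxide, [Na+].[OH-]; tert-butyldiphenylsilyl chloride (TBDPSCl), CC(C)(C)[Si](Cl)(c1ccccc1)c1ccccc1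
Why: Saponification opens the lactone, silylation caps both the hydroxyl and the carboxylate, and selective carbonate hydrolysis of the labile silyl ester should leave the robust primary TBDPS ether and the free acid.

Step 5
Reactants: 10 (3R)-4-[(tert-butyldiphenylsilyl)oxy]-3-[(3,4-dimethoxyphenyl)methyl]butanoic acid
Product: 11 (4R,5S)-4-{[(tert-butyldiphenylsilyl)oxy]methyl}-5-(3,4-dimethoxyphenyl)oxolan-2-one
Conditions: graphite anode, Pt cathode, undivided cell, constant current (ca. 3 mA cm−2, 2.2 F mol−1), n-Bu4NPF6 (0.1 M), 2,6-lutidine (2 equiv), CH2Cl2/HFIP (4:1), rt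
Reagents that add atoms: none
Why: The 3,4-dimethoxyphenyl ring is the most easily oxidised group of 10, so the anode should give its radical cation, which loses a benzylic proton to 2,6-lutidine; a second electron transfer gives a benzylic cation stabilised by the para methoxy group, and the carboxyl oxygen captures it while protons are reduced to H2 at the cathode. The closest known reaction type is the anodic (or quinone-mediated) dehydrogenative benzylic C–H lactonisation of 4-arylbutanoic acids to γ-aryl-γ-butyrolactones. The single ring formed, the five-membered lactone, closes in a 5-exo-trig mode onto the cationic benzylic carbon. The new stereocentre C5 of the lactone (C1 of the target) is controlled by the existing C4 centre (C2 of the target): in the envelope transition state the aryl group and the silyloxymethyl group should take opposite faces, and the trans lactone is also the more stable isomer, so any reversible ionisation of the benzylic C–O bond would lead to the same product. The step needs chemoselectivity for arene oxidation over Kolbe-type decarboxylation and over re-oxidation of the product; the low potential of the veratryl ring, a carbon anode at low current density, the weak base in HFIP and the electron-withdrawing acyloxy group in 11 should secure it. Site selectivity is given because only one benzylic CH2 group is present and only five-ring closure is possible, and the anisyl styrene, which would be oxidised even more easily, is not yet in the molecule.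

Step 6
Reactants: 11 (4R,5S)-4-{[(tert-butyldiphenylsilyl)oxy]methyl}-5-(3,4-dimethoxyphenyl)oxolan-2-one
Product: 12 (4R,5S)-4-{[(tert-butyldiphenylsilyl)oxy]methyl}-5-(3,4-dimethoxyphenyl)oxolan-2-ol (both anomers, in equilibrium with the open γ-hydroxy aldehyde form)
Conditions: i-Bu2AlH (DIBAL-H, 1.1 equiv), CH2Cl2, −78 °C; aq. KNaC4H4O6 (potassium sodium tartrate)
Reagents that add atoms: none
Why: Partial reduction of a lactone with DIBAL-H at low temperature should stop at the aluminium hemiacetal, which gives the lactol on work-up; the silyl ether and both stereocentres are untouched.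

Step 7
Reactants: 12 (4R,5S)-4-{[(tert-butyldiphenylsilyl)oxy]methyl}-5-(3,4-dimethoxyphenyl)oxolan-2-ol; 13 diethyl [(4-methoxyphenyl)methyl]phosphonate
Product: 14 (1S,2R,4E)-2-{[(tert-butyldiphenylsilyl)oxy]methyl}-1-(3,4-dimethoxyphenyl)-5-(4-methoxyphenyl)pent-4-en-1-ol
Conditions: 13 (3 equiv), KOtBu (3 equiv), THF/DMF, 0 °C to rt
Reagents that add atoms: none
Why: Horner–Wadsworth–Emmons olefination: the lactol reacts through its ring-opened aldehyde form with the benzylic phosphonate anion, and reversible addition followed by phosphate elimination should give the conjugated E alkene; neither stereocentre is α to the aldehyde, and a base-induced silyl shift between the two oxygens would be harmless because the silyl group is removed next.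

Step 8
Reactants: 14 (1S,2R,4E)-2-{[(tert-butyldiphenylsilyl)oxy]methyl}-1-(3,4-dimethoxyphenyl)-5-(4-methoxyphenyl)pent-4-en-1-ol
Product: 15 (1S,2R)-1-(3,4-dimethoxyphenyl)-2-[(2E)-3-(4-methoxyphenyl)prop-2-en-1-yl]propane-1,3-diol
Conditions: n-Bu4NF (1.2 equiv), THF, 0 °C to rt; H2O
Reagents that add atoms: none
Why: Fluoride-mediated desilylation driven by the strong Si–F bond; nothing else in 14 is labile to fluoride or mild base.

Step 9
Reactants: 16 but-2-yn-1-ol
Product: 17 (2Z)-2-(tributylstannyl)but-2-en-1-ol
Conditions: Bu3SnH (1.1 equiv), [Cp*RuCl]4 (1.5 mol%), CH2Cl2, rt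
Reagents that add atoms: tributyltin hydride, CCCC[SnH](CCCC)CCCC
Why: Ruthenium-catalysed trans-hydrostannation of a propargylic alcohol: a hydrogen bond from the hydroxyl to the chloride ligand should steer tin to the proximal alkyne carbon, and the trans addition mode places H and Sn on opposite sides, so the methyl group ends cis to tin.

Step 10
Reactants: 17 (2Z)-2-(tributylstannyl)but-2-en-1-ol
Product: 18 tert-butyldimethyl{[(2Z)-2-(tributylstannyl)but-2-en-1-yl]oxy}silane
Conditions: TBSCl (1.1 equiv), imidazole, CH2Cl2, 0 °C to rt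
Reagents that add atoms: tert-butyldimethylsilyl chloride (TBSCl), CC(C)(C)[Si](C)(C)Cl
Why: Imidazole-assisted silylation of a primary alcohol under conditions too mild to protodestannylate the alkenylstannane.

Step 11
Reactants: 18 tert-butyldimethyl{[(2Z)-2-(tributylstannyl)but-2-en-1-yl]oxy}silane
Product: 20 (2Z)-2-{[(tert-butyldimethylsilyl)oxy]methyl}but-2-enoic acid, via alkenyllithium 19 (not isolated)
Conditions: n-BuLi (1.1 equiv), THF, −78 °C; CO2 (dry gas), −78 °C to 0 °C; then 1 M HCl to pH 3–4, 0 °C
Reagents that add atoms: carbon dioxide, O=C=O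
Why: Tin–lithium exchange should give the configurationally stable alkenyllithium 19 with retention at −78 °C, and carboxylation also proceeds with retention, so the methyl group ends cis to the carboxyl group (Z).

Step 12
Reactants: 15 (1S,2R)-1-(3,4-dimethoxyphenyl)-2-[(2E)-3-(4-methoxyphenyl)prop-2-en-1-yl]propane-1,3-diol; 20 (2Z)-2-{[(tert-butyldimethylsilyl)oxy]methyl}but-2-enoic acid
Product: 21 (2R,4E)-2-[(S)-(3,4-dimethoxyphenyl)(hydroxy)methyl]-5-(4-methoxyphenyl)pent-4-en-1-yl (2Z)-2-{[(tert-butyldimethylsilyl)oxy]methyl}but-2-enoate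
Conditions: PPh3 (1.3 equiv), DIAD (1.3 equiv, slow addition), 20 (1.2 equiv), THF, −20 °C to 0 °C
Reagents that add atoms: none
Why: Mitsunobu esterification: the less hindered primary hydroxyl should form the alkoxyphosphonium ion preferentially and be displaced by the carboxylate at a CH2 group (no stereocentre involved); the acid acts only as a nucleophile and is never activated as an acyl electrophile, so the Z enoate should not isomerise.

Step 13
Reactants: 21 (2R,4E)-2-[(S)-(3,4-dimethoxyphenyl)(hydroxy)methyl]-5-(4-methoxyphenyl)pent-4-en-1-yl (2Z)-2-{[(tert-butyldimethylsilyl)oxy]methyl}but-2-enoate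
Product: 22 (2R,4E)-2-[(S)-(3,4-dimethoxyphenyl)(hydroxy)methyl]-5-(4-methoxyphenyl)pent-4-en-1-yl (2Z)-2-(hydroxymethyl)but-2-enoate
Conditions: HF·pyridine, pyridine, THF, 0 °C to rt
Reagents that add atoms: none
Why: Buffered fluoride desilylation of the primary allylic TBS ether; the weakly acidic, non-basic medium should avoid acyl migration to the benzylic hydroxyl, Z-to-E isomerisation and ionisation of the electron-rich benzylic alcohol.

**Compound list**
1 | 3,4-dimethoxybenzaldehyde | COc1ccc(C=O)cc1OC | starting material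
2 | dimethyl succinate | COC(=O)CCC(=O)OC | starting material
3 | methyl 2-(3,4-dimethoxyphenyl)-5-oxooxolane-3-carboxylate (paraconate lactone, racemic diastereomer mixture) | COC(=O)C1CC(=O)OC1c1ccc(OC)c(OC)c1 | intermediate
4 | (3E)-4-(3,4-dimethoxyphenyl)-3-(methoxycarbonyl)but-3-enoic acid | OC(=O)C/C(=C\c1ccc(OC)c(OC)c1)C(=O)OC | intermediate
5 | (3R)-4-(3,4-dimethoxyphenyl)-3-(methoxycarbonyl)butanoic acid | OC(=O)C[C@H](C(=O)OC)Cc1ccc(OC)c(OC)c1 | intermediate
6 | (3R)-4-(3,4-dimethoxyphenyl)-3-(hydroxymethyl)butanoic acid | OC(=O)C[C@H](CO)Cc1ccc(OC)c(OC)c1 | intermediate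
7 | (4R)-4-[(3,4-dimethoxyphenyl)methyl]oxolan-2-one | O=C1C[C@@H](Cc2ccc(OC)c(OC)c2)CO1 | intermediate
8 | sodium (3R)-4-(3,4-dimethoxyphenyl)-3-(hydroxymethyl)butanoate | [Na+].[O-]C(=O)C[C@H](CO)Cc1ccc(OC)c(OC)c1 | intermediate
9 | tert-butyldiphenylsilyl (3R)-4-[(tert-butyldiphenylsilyl)oxy]-3-[(3,4-dimethoxyphenyl)methyl]butanoate | CC(C)(C)[Si](c1ccccc1)(c1ccccc1)OC(=O)C[C@H](CO[Si](c1ccccc1)(c1ccccc1)C(C)(C)C)Cc1ccc(OC)c(OC)c1 | intermediate
10 | (3R)-4-[(tert-butyldiphenylsilyl)oxy]-3-[(3,4-dimethoxyphenyl)methyl]butanoic acid | OC(=O)C[C@H](CO[Si](c1ccccc1)(c1ccccc1)C(C)(C)C)Cc1ccc(OC)c(OC)c1 | intermediate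
11 | (4R,5S)-4-{[(tert-butyldiphenylsilyl)oxy]methyl}-5-(3,4-dimethoxyphenyl)oxolan-2-one (trans) | O=C1C[C@H](CO[Si](c2ccccc2)(c2ccccc2)C(C)(C)C)[C@@H](c2ccc(OC)c(OC)c2)O1 | intermediate
12 | (4R,5S)-4-{[(tert-butyldiphenylsilyl)oxy]methyl}-5-(3,4-dimethoxyphenyl)oxolan-2-ol (both anomers) | OC1C[C@H](CO[Si](c2ccccc2)(c2ccccc2)C(C)(C)C)[C@@H](c2ccc(OC)c(OC)c2)O1 | intermediate
13 | diethyl [(4-methoxyphenyl)methyl]phosphonate | CCOP(=O)(Cc1ccc(OC)cc1)OCC | starting material
14 | (1S,2R,4E)-2-{[(tert-butyldiphenylsilyl)oxy]methyl}-1-(3,4-dimethoxyphenyl)-5-(4-methoxyphenyl)pent-4-en-1-ol | CC(C)(C)[Si](c1ccccc1)(c1ccccc1)OC[C@@H](C/C=C/c1ccc(OC)cc1)[C@H](O)c1ccc(OC)c(OC)c1 | intermediate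
15 | (1S,2R)-1-(3,4-dimethoxyphenyl)-2-[(2E)-3-(4-methoxyphenyl)prop-2-en-1-yl]propane-1,3-diol | OC[C@@H](C/C=C/c1ccc(OC)cc1)[C@H](O)c1ccc(OC)c(OC)c1 | intermediate
16 | but-2-yn-1-ol | CC#CCO | starting material
17 | (2Z)-2-(tributylstannyl)but-2-en-1-ol | C/C=C(/CO)[Sn](CCCC)(CCCC)CCCC | intermediate
18 | tert-butyldimethyl{[(2Z)-2-(tributylstannyl)but-2-en-1-yl]oxy}silane | C/C=C(/CO[Si](C)(C)C(C)(C)C)[Sn](CCCC)(CCCC)CCCC | intermediate
19 | [(2E)-1-{[tert-butyl(dimethyl)silyl]oxy}but-2-en-2-yl]lithium (geometry retained; the descriptor changes only because Li ranks below C) | C/C=C(/CO[Si](C)(C)C(C)(C)C)[Li] | intermediate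
20 | (2Z)-2-{[(tert-butyldimethylsilyl)oxy]methyl}but-2-enoic acid | C/C=C(/CO[Si](C)(C)C(C)(C)C)C(=O)O | intermediate
21 | (2R,4E)-2-[(S)-(3,4-dimethoxyphenyl)(hydroxy)methyl]-5-(4-methoxyphenyl)pent-4-en-1-yl (2Z)-2-{[(tert-butyldimethylsilyl)oxy]methyl}but-2-enoate | C/C=C(/CO[Si](C)(C)C(C)(C)C)C(=O)OC[C@@H](C/C=C/c1ccc(OC)cc1)[C@H](O)c1ccc(OC)c(OC)c1 | intermediate
22 | (2R,4E)-2-[(S)-(3,4-dimethoxyphenyl)(hydroxy)methyl]-5-(4-methoxyphenyl)pent-4-en-1-yl (2Z)-2-(hydroxymethyl)but-2-enoate (CNP0280662.1) | C/C=C(/CO)C(=O)OC[C@@H](C/C=C/c1ccc(OC)cc1)[C@H](O)c1ccc(OC)c(OC)c1 | target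

**Total step count:** 13
**Longest linear sequence:** 10 steps (steps 1–8, 12 and 13); the side-chain acid takes 3 steps (9–11).

**Steps most likely to fail**

1. Step 5. Anodic decarboxylation of the carboxylate, further oxidation or aryl coupling of the electron-rich ring, or insufficient facial discrimination in the ring closure could erode the yield or the trans selectivity. The fallback sets out from 10 and returns at 11; it reaches the C1 oxygen through the ketone oxidation level and sets C1 by reagent control. Methylation (Me3SiCHN2, MeOH/toluene) would give methyl (3R)-4-[(tert-butyldiphenylsilyl)oxy]-3-[(3,4-dimethoxyphenyl)methyl]butanoate F1. Radical benzylic oxidation (N-hydroxyphthalimide cat., Co(OAc)2 cat., O2, MeCN), which passes through no benzylic cation, would give methyl (3R)-3-{[(tert-butyldiphenylsilyl)oxy]methyl}-4-(3,4-dimethoxyphenyl)-4-oxobutanoate F2. Corey–Bakshi–Shibata reduction with (R)-Me-CBS and BH3·SMe2 (THF, −20 °C; aryl as the large group, non-basic so the α-centre is not epimerised) would give methyl (3R,4S)-3-{[(tert-butyldiphenylsilyl)oxy]methyl}-4-(3,4-dimethoxyphenyl)-4-hydroxybutanoate F3. This should close to 11 with loss of methanol on warming with catalytic pyridinium p-toluenesulfonate in toluene.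

2. Step 7. Little open aldehyde may be present at equilibrium, so olefination could be slow and lose out to base-induced aldol self-condensation, or the E selectivity could erode. The fallback sets out from 12 and returns at 14. Wittig methylenation (Ph3PCH3Br, KOtBu, THF, 0 °C to rt), a reaction well established for lactols, would give (1S,2R)-2-{[(tert-butyldiphenylsilyl)oxy]methyl}-1-(3,4-dimethoxyphenyl)pent-4-en-1-ol F4. E-selective cross-metathesis with excess 4-methoxystyrene (second-generation Grubbs catalyst, RuCl2(=CHPh)(PCy3)(SIMes), CH2Cl2, 40 °C) would then give 14.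

3. Step 12. Activation of the secondary, electron-rich benzylic hydroxyl could compete with activation of the primary one, leading to ionisation, esterification at the wrong oxygen or elimination. The fallback sets out from 15 and returns at 21; it separates activation of the primary carbon from the ester-forming event. Primary-selective sulfonylation (TsCl 1.05 equiv, pyridine, CH2Cl2, 0 °C) would give (2R,3S)-3-(3,4-dimethoxyphenyl)-3-hydroxy-2-[(2E)-3-(4-methoxyphenyl)prop-2-en-1-yl]propyl 4-methylbenzenesulfonate F5. SN2 displacement with the preformed cesium salt of 20 (from 20 and 0.5 equiv Cs2CO3; DMF, 40 °C, no excess base, to suppress oxetane formation) would give 21, again without acyl activation of the Z acid.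

**Further compounds**
F1 | step 5 | methyl (3R)-4-[(tert-butyldiphenylsilyl)oxy]-3-[(3,4-dimethoxyphenyl)methyl]butanoate | COC(=O)C[C@H](CO[Si](c1ccccc1)(c1ccccc1)C(C)(C)C)Cc1ccc(OC)c(OC)c1
F2 | step 5 | methyl (3R)-3-{[(tert-butyldiphenylsilyl)oxy]methyl}-4-(3,4-dimethoxyphenyl)-4-oxobutanoate | COC(=O)C[C@H](CO[Si](c1ccccc1)(c1ccccc1)C(C)(C)C)C(=O)c1ccc(OC)c(OC)c1
F3 | step 5 | methyl (3R,4S)-3-{[(tert-butyldiphenylsilyl)oxy]methyl}-4-(3,4-dimethoxyphenyl)-4-hydroxybutanoate | COC(=O)C[C@H](CO[Si](c1ccccc1)(c1ccccc1)C(C)(C)C)[C@@H](c1ccc(OC)c(OC)c1)O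
F4 | step 7 | (1S,2R)-2-{[(tert-butyldiphenylsilyl)oxy]methyl}-1-(3,4-dimethoxyphenyl)pent-4-en-1-ol | CC(C)(C)[Si](c1ccccc1)(c1ccccc1)OC[C@@H](CC=C)[C@H](O)c1ccc(OC)c(OC)c1
F5 | step 12 | (2R,3S)-3-(3,4-dimethoxyphenyl)-3-hydroxy-2-[(2E)-3-(4-methoxyphenyl)prop-2-en-1-yl]propyl 4-methylbenzenesulfonate | Cc1ccc(cc1)S(=O)(=O)OC[C@@H](C/C=C/c1ccc(OC)cc1)[C@H](O)c1ccc(OC)c(OC)c1
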